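**Retrosynthetic overview**

1. Numbering is that of the chromenone (O1, C2, C3, C4, C4a, C5–C8, C8a); ring A is the 4-pyranone, ring B the carbocycle. The (5S)-carbinol is traced back to the C5 ketone, reduced last by asymmetric transfer hydrogenation.
2. Ring B is cut at C6–C7 and C4a–C5 into a 2-ethenyl-6-alkyl-4H-pyran-4-one (diene C7=C8–C8a=C4a) and 1,1-diethoxyethene (C6=C5 at the ketone oxidation level). They are joined by an inverse-electron-demand Diels-Alder reaction, followed in the same flask by rearomatisation of ring A and ketal hydrolysis.
3. Enabling feature: C5 sits on C4a, the alpha carbon, and C7 is the delta carbon of the vinylogous system O=C4–C4a=C8a–C8=C7 that ring A offers once C7=C8 is a vinyl group. The oxygen on C5 is therefore the donor of an electron-rich two-carbon partner, and the aromatic 4-pyranone re-forms as the thermodynamic sink.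
4. The vinyl pyranone comes from 2,6-dimethyl-4H-pyran-4-one by two lateral metalations: alkylation with (Z)-1-iodohexadec-11-ene (from the Z-alcohol), then Mannich aminomethylation and Hofmann-type elimination.
5. Order of ring formation: ring A is bought; ring B is the only ring closed (step 5).

Key step: step 5

Assumption: (Z)-hexadec-11-en-1-ol (a pheromone component) is taken as commercially available, and the sense of induction in step 6 is taken from the reduction of 1-tetralone-type ketones, with C4a playing the part of the aryl carbon.

**Route**

Step 1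
Reactants: 1 (Z)-hexadec-11-en-1-ol
Product: 2 (Z)-1-iodohexadec-11-ene [(5Z)-16-iodohexadec-5-ene]
Conditions: I2, PPh3, imidazole, CH2Cl2, 0 °C to rt, dark
Reagents that add atoms: iodine, II
Why: Appel-type iodination (activation of the primary alcohol as an alkoxyphosphonium ion and SN2 displacement by iodide) should give the primary iodide without touching or isomerising the remote Z-alkene.

Step 2
Reactants: 3 2,6-dimethyl-4H-pyran-4-one; 2 (Z)-1-iodohexadec-11-ene
Product: 5 2-[(12Z)-heptadec-12-en-1-yl]-6-methyl-4H-pyran-4-one, via lithium dienolate 4 (not isolated)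
Conditions: 3 (2.5 equiv), LiN(iPr)2 (2.4 equiv), THF, −78 °C; then 2 (1 equiv), DMPU, −78 to −20 °C
Reagents that add atoms: none
Why: Lateral (vinylogous) deprotonation of one methyl group of the gamma-pyrone gives the 2-methylidene-2H-pyran-4-olate, which should be alkylated at its exocyclic carbon by the primary iodide (SN2 alkylation of a dienolate at the gamma position, restoring the pyranone), and the excess of the cheap pyranone should suppress double alkylation.

Step 3
Reactants: 5 2-[(12Z)-heptadec-12-en-1-yl]-6-methyl-4H-pyran-4-one
Product: 7 2-[2-(dimethylamino)ethyl]-6-[(12Z)-heptadec-12-en-1-yl]-4H-pyran-4-one, via lithium dienolate 6 (not isolated)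
Conditions: LiN(iPr)2 (1.1 equiv), THF, −78 °C; then CH2=NMe2+ I−, −78 to 0 °C
Reagents that add atoms: dimethylmethylideneammonium iodide (Eschenmoser's salt), C=[N+](C)C.[I-]
Why: Kinetic lateral deprotonation should occur at the methyl group in preference to the more hindered chain methylene, and the dienolate should be aminomethylated at the exocyclic carbon by the iminium salt (vinylogous Mannich reaction).

Step 4
Reactants: 7 2-[2-(dimethylamino)ethyl]-6-[(12Z)-heptadec-12-en-1-yl]-4H-pyran-4-one
Product: 9 2-ethenyl-6-[(12Z)-heptadec-12-en-1-yl]-4H-pyran-4-one, via trimethylammonium iodide 8 (not isolated)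
Conditions: MeI (3 equiv), MeCN, rt; evaporation; then DBU (1.2 equiv), MeCN, 0 °C to rt, BHT (trace)
Reagents that add atoms: none
Why: Quaternisation of the amine (Menshutkin reaction) turns it into a leaving group beta to the acidic lateral C–H bonds, so that DBU should effect an E1cB-type Hofmann elimination to the vinyl pyranone, as with Mannich-base methiodides of ketones.

Step 5
Reactants: 9 2-ethenyl-6-[(12Z)-heptadec-12-en-1-yl]-4H-pyran-4-one; 10 1,1-diethoxyethene (ketene diethyl acetal)
Product: 13 2-[(12Z)-heptadec-12-en-1-yl]-7,8-dihydro-4H-chromene-4,5(6H)-dione, via Diels-Alder adduct 11 (not isolated), via diethyl ketal 12 (not isolated)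
Conditions: 10 (4 equiv), Et3N (cat.), BHT (cat.), toluene, 110 °C, sealed tube; then 1 M HCl, THF, rt
Reagents that add atoms: water, O
Why: The vinyl group and the C4a=C8a bond of ring A make up an electron-poor diene (C7=C8–C8a=C4a, conjugated to the C4 carbonyl) that should combine with the electron-rich ketene acetal in an inverse-electron-demand Diels-Alder reaction, a strongly asynchronous [4+2] process in which the C6–C7 bond leads and the C4a–C5 bond follows (in the stepwise limit a 1,6-conjugate addition that gives a pyranone dienolate and a dialkoxycarbenium ion, which then collapse). The closest known reaction type is the cycloaddition of 2-vinylchromones, the benzo-fused 2-vinyl-4-pyranones, with enamines and other electron-rich alkenes. Ring B is the only ring closed, by intermolecular [4+2] cycloaddition (in the stepwise limit a 6-(enolexo)-exo-trig attack of C4a on C5), after which a base-assisted 1,3-proton shift from C4a to C8 restores the aromatic 4-pyranone and makes the sequence irreversible, and aqueous acid unmasks the C5 ketal as the ketone. No stereocenter leaves the step: C4a is stereogenic only in adduct 11 (formed as a racemate) and becomes trigonal on rearomatisation, while C5 is delivered at the ketone level and its configuration is left to the catalyst of step 6. The regioselectivity that is needed (acetal carbon to C4a, methylene carbon to C7) is secured by the polarisation of both partners, since C7 is the unhindered delta terminus of the dienone with the largest LUMO coefficient and the methylene carbon of the ketene acetal carries the largest HOMO coefficient. The site selectivity that is needed is secured because the isolated Z-alkene of the chain is unactivated and does not react with a nucleophilic dienophile.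

Step 6
Reactants: 13 2-[(12Z)-heptadec-12-en-1-yl]-7,8-dihydro-4H-chromene-4,5(6H)-dione
Product: 14 (5S)-2-[(12Z)-heptadec-12-en-1-yl]-5-hydroxy-5,6,7,8-tetrahydro-4H-chromen-4-one
Conditions: RuCl[(S,S)-TsDPEN](p-cymene) (1 mol %), HCO2H/Et3N (5:2), EtOAc, 30 °C
Reagents that add atoms: none
Why: Noyori asymmetric transfer hydrogenation should reduce only the C5 ketone (C4 is a vinylogous ester carbonyl inside the aromatic pyranone and the isolated Z-alkene is inert to the ruthenium hydride), and the (S,S)-catalyst should deliver hydride to the face that gives the (S)-alcohol, as it does with 1-tetralone, the sp2 carbon C4a taking the place of the aryl group in the CH/pi-controlled transition state.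

**Compound list**

1 | (Z)-hexadec-11-en-1-ol | CCCC/C=C\CCCCCCCCCCO | starting material
2 | (Z)-1-iodohexadec-11-ene | CCCC/C=C\CCCCCCCCCCI | intermediate
3 | 2,6-dimethyl-4H-pyran-4-one | Cc1cc(=O)cc(C)o1 | starting material
4 | lithium 6-methyl-2-methylidene-2H-pyran-4-olate (lateral lithium dienolate of 3) | [Li+].[O-]C1=CC(=C)OC(C)=C1 | intermediate
5 | 2-[(12Z)-heptadec-12-en-1-yl]-6-methyl-4H-pyran-4-one | CCCC/C=C\CCCCCCCCCCCc1cc(=O)cc(C)o1 | intermediate
6 | lithium 6-[(12Z)-heptadec-12-en-1-yl]-2-methylidene-2H-pyran-4-olate (lateral lithium dienolate of 5) | CCCC/C=C\CCCCCCCCCCCC1=CC([O-])=CC(=C)O1.[Li+] | intermediate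
7 | 2-[2-(dimethylamino)ethyl]-6-[(12Z)-heptadec-12-en-1-yl]-4H-pyran-4-one | CCCC/C=C\CCCCCCCCCCCc1cc(=O)cc(CCN(C)C)o1 | intermediate
8 | 2-{6-[(12Z)-heptadec-12-en-1-yl]-4-oxo-4H-pyran-2-yl}-N,N,N-trimethylethanaminium iodide | CCCC/C=C\CCCCCCCCCCCc1cc(=O)cc(CC[N+](C)(C)C)o1.[I-] | intermediate
9 | 2-ethenyl-6-[(12Z)-heptadec-12-en-1-yl]-4H-pyran-4-one | CCCC/C=C\CCCCCCCCCCCc1cc(=O)cc(C=C)o1 | intermediate
10 | 1,1-diethoxyethene | C=C(OCC)OCC | starting material
11 | 5,5-diethoxy-2-[(12Z)-heptadec-12-en-1-yl]-4a,5,6,7-tetrahydro-4H-chromen-4-one (C8=C8a double bond, racemic at C4a) | CCCC/C=C\CCCCCCCCCCCC1=CC(=O)C2C(=CCCC2(OCC)OCC)O1 | intermediate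
12 | 5,5-diethoxy-2-[(12Z)-heptadec-12-en-1-yl]-5,6,7,8-tetrahydro-4H-chromen-4-one | CCCC/C=C\CCCCCCCCCCCc1cc(=O)c2c(o1)CCCC2(OCC)OCC | intermediate
13 | 2-[(12Z)-heptadec-12-en-1-yl]-7,8-dihydro-4H-chromene-4,5(6H)-dione | CCCC/C=C\CCCCCCCCCCCc1cc(=O)c2c(o1)CCCC2=O | intermediate
14 | (5S)-2-[(12Z)-heptadec-12-en-1-yl]-5-hydroxy-5,6,7,8-tetrahydro-4H-chromen-4-one | CCCC/C=C\CCCCCCCCCCCc1cc(=O)c2c(o1)CCC[C@@H]2O | target

**Step count and risks**

Total step count: 6. Longest linear sequence: 6 steps (from 1 to 14).

Steps most likely to fail:

1. Step 5. The cycloaddition may be too slow at a temperature the vinyl pyranone tolerates, so that polymerisation of the diene or closure of the zwitterion to a four-membered ring competes with closure of ring B. The fallback forms the same two bonds one after the other by anionic chemistry and sets out from 9. The lithium enolate of ethyl acetate (LiN(SiMe3)2, EtOAc, THF, −78 °C) should add to the terminal vinyl carbon in a 1,6-Michael addition to give ethyl 4-{6-[(12Z)-heptadec-12-en-1-yl]-4-oxo-4H-pyran-2-yl}butanoate F1. Treatment of this ester with KOtBu in THF (0 °C to rt) should form the lateral dienolate, which is acylated at C4a by the ester in a Dieckmann-type closure driven by deprotonation of the resulting 1,3-dicarbonyl unit. Acidic work-up brings the route back at 13.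

2. Step 3. The second lateral deprotonation may lack site selectivity (methyl against chain methylene), or the ambident dienolate may be attacked at a ring carbon. The fallback builds ring A instead of functionalising it and sets out from 2. The dilithio dianion of pentane-2,4-dione (LiN(iPr)2, 2 equiv, THF, 0 °C) should be alkylated at its terminal carbon by 2 to give (16Z)-henicos-16-ene-2,4-dione F2. A second double deprotonation, which for beta-diketones classically takes place at the terminal methyl group, and Claisen acylation with methyl 3-(dimethylamino)propanoate should give (19Z)-1-(dimethylamino)tetracos-19-ene-3,5,7-trione F3. Cyclodehydration of this 1,3,5-triketone with methanolic HCl, followed by neutralisation with NaHCO3, closes the 4-pyranone and brings the route back at 7.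

3. Step 6. Hydride transfer to a ketone that is deactivated as a vinylogous ester may be slow or poorly face-selective, or conjugate reduction of the pyranone may compete. The fallback replaces asymmetric catalysis by resolution and sets out from 13. Luche reduction (NaBH4, CeCl3·7H2O, MeOH, −20 °C) should give rac-2-[(12Z)-heptadec-12-en-1-yl]-5-hydroxy-5,6,7,8-tetrahydro-4H-chromen-4-one F4. Kinetic resolution with Candida antarctica lipase B and vinyl acetate in tert-butyl methyl ether should acetylate the (5R)-alcohol, as expected from the Kazlauskas rule, to (5R)-2-[(12Z)-heptadec-12-en-1-yl]-4-oxo-5,6,7,8-tetrahydro-4H-chromen-5-yl acetate F5. The unreacted (5S)-alcohol is separated by chromatography, which brings the route back at 14.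

**Further compounds**

F1 | step 5 | ethyl 4-{6-[(12Z)-heptadec-12-en-1-yl]-4-oxo-4H-pyran-2-yl}butanoate | CCCC/C=C\CCCCCCCCCCCc1cc(=O)cc(CCCC(=O)OCC)o1
F2 | step 3 | (16Z)-henicos-16-ene-2,4-dione | CCCC/C=C\CCCCCCCCCCCC(=O)CC(=O)C
F3 | step 3 | (19Z)-1-(dimethylamino)tetracos-19-ene-3,5,7-trione | CCCC/C=C\CCCCCCCCCCCC(=O)CC(=O)CC(=O)CCN(C)C
F4 | step 6 | rac-2-[(12Z)-heptadec-12-en-1-yl]-5-hydroxy-5,6,7,8-tetrahydro-4H-chromen-4-one | CCCC/C=C\CCCCCCCCCCCc1cc(=O)c2c(o1)CCCC2O
F5 | step 6 | (5R)-2-[(12Z)-heptadec-12-en-1-yl]-4-oxo-5,6,7,8-tetrahydro-4H-chromen-5-yl acetate | CCCC/C=C\CCCCCCCCCCCc1cc(=O)c2c(o1)CCC[C@H]2OC(C)=O
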